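## Plan

1. Cuts, in retrosynthetic order: the two O–CH2CH2SiMe3 bonds at O3 and O7. Then C4a–C5 of ring A, with the C5–C8 σ-bond restored, which folds ring A back into a 4-methoxycyclobutenone on pyranone C6. Then O8–CH3, C8–C8a (pyranone carbanion plus semisquarate) and C2–C1' (cross-coupling).
2. Enabling feature: ring A has para oxygens at C5 (OH) and C8 (OMe), a third oxygen at C7 and hydrogen only at C6, and its C4a–C8a edge is the C5=C6 double bond of the 4-pyranone ring C. A four-membered ring reading C=O / CH / C–OR / C(OMe) on pyranone C6 therefore maps one to one onto C5 / C6 / C7 / C8.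
3. Forward order: ring C is bought as pyromeconic acid and ring B is joined at C2. The squarate-derived ring is attached at C6, ring A arises last by thermal ring expansion, and fluoride then frees O3 and O7.
4. Stereochemistry: none has to be set. The only stereocentres on the way (the carbinol carbon of the hydride adduct, the quaternary cyclobutenone carbon and C4a of the dienone) are racemic and become sp2.

Key step: step 9

Remark: the target has no stereocentre and no configurable double bond, so it is one achiral compound and nothing has to be resolved.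

Abbreviations and numbering: TMSE = 2-(trimethylsilyl)ethyl; prenyl = 3-methylbut-2-en-1-yl. Pyranone atoms are numbered as in the flavone (O1, C2 aryl, C3 oxygen, C4 carbonyl, C5–H, C6).

## Route

Step 1
Reactants: 1 squaric acid
Product: 2 bis(TMSE) squarate (3,4-bis[2-(trimethylsilyl)ethoxy]cyclobut-3-ene-1,2-dione)
Conditions: TMSCH2CH2OH (4 equiv), toluene, Dean–Stark, reflux
Reagents that add atoms: 2-(trimethylsilyl)ethanol, C[Si](C)(C)CCO
Why: Squaric acid is a strong vinylogous diacid that esterifies primary alcohols without added catalyst once water is removed azeotropically (Fischer-type esterification, as for dibutyl squarate), and a primary β-silyl alcohol should not ionise under these conditions.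

Step 2
Reactants: 2 bis(TMSE) squarate
Product: 4 3-(TMSE-oxy)cyclobut-3-ene-1,2-dione (TMSE semisquarate), via hydroxycyclobutenone 3 (not isolated)
Conditions: LiAlH(Ot-Bu)3, THF, −78 → −20 °C; 2 M HCl, CH2Cl2, 0 °C → rt
Reagents that add atoms: water, O (supplies the oxygen of the new carbonyl group while the carbinol OH leaves as water)
Why: The bulky hydride adds once and 1,2 to a squarate carbonyl, and acid then ionises the allylic carbinol and hydrolyses the alkoxy-stabilised cation with loss of one silylethanol (the standard addition/acid-transposition route from dialkyl squarates to 3-alkoxycyclobutenediones, here with hydride as the nucleophile).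

Step 3
Reactants: 5 4-hydroxyphenylboronic acid pinacol ester; 6 prenyl bromide
Product: 7 4-(prenyloxy)phenylboronic acid pinacol ester
Conditions: K2CO3, acetone, 50 °C
Reagents that add atoms: none
Why: Williamson ether synthesis of a phenoxide with a primary allylic bromide (SN2), under which the pinacol boronate is inert.

Step 4
Reactants: 8 pyromeconic acid (3-hydroxy-4H-pyran-4-one)
Product: 9 3-hydroxy-2-iodo-4H-pyran-4-one
Conditions: NIS, DMF, 0 °C → rt
Reagents that add atoms: N-iodosuccinimide, O=C1CCC(=O)N1I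
Why: Electrophilic iodination of the enol, since C2 (the carbon ortho to the 3-hydroxy group) is the position at which 3-hydroxy-4-pyranones take up halogens, aldehydes and Mannich electrophiles.

Step 5
Reactants: 9 3-hydroxy-2-iodo-4H-pyran-4-one
Product: 10 2-iodo-3-(TMSE-oxy)-4H-pyran-4-one
Conditions: TMSCH2CH2OH, PPh3, DIAD, THF, 0 °C → rt
Reagents that add atoms: 2-(trimethylsilyl)ethanol, C[Si](C)(C)CCO
Why: Mitsunobu etherification is the usual way to aryl-type TMSE ethers and suits an enol of pKa about 8; the group withstands base, palladium and organolithium reagents, and its later cleavage releases no formaldehyde that could attack the electron-rich C6.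

Step 6
Reactants: 10 2-iodo-3-(TMSE-oxy)-4H-pyran-4-one; 7 4-(prenyloxy)phenylboronic acid pinacol ester
Product: 11 2-[4-(prenyloxy)phenyl]-3-(TMSE-oxy)-4H-pyran-4-one
Conditions: Pd(dppf)Cl2 (5 mol %), K2CO3, dioxane–H2O (9:1), 80 °C
Reagents that add atoms: none
Why: Suzuki–Miyaura coupling of a 2-halo-4-pyranone, whose C–I bond at the β-carbon of an enone adds readily to Pd(0), while the aryl prenyl ether ionises far too slowly with Pd(0) to interfere.

Step 7
Reactants: 11 2-[4-(prenyloxy)phenyl]-3-(TMSE-oxy)-4H-pyran-4-one; 4 TMSE semisquarate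
Product: 13 (±)-4-hydroxy-4-{4-oxo-2-[4-(prenyloxy)phenyl]-3-(TMSE-oxy)-4H-pyran-6-yl}-3-(TMSE-oxy)cyclobut-2-en-1-one, via 6-lithiopyranone 12 (not isolated)
Conditions: LiTMP (from TMPH, n-BuLi), THF, −78 °C, 20 min; cannulated into 4 (1.2 equiv), THF, −78 °C; aq NH4Cl at −78 °C
Reagents that add atoms: none
Why: Proposed new method: C6–H is the vinylic hydrogen next to the ring oxygen and β to the carbonyl group, so a hindered lithium amide should remove it kinetically, and the resulting sp2 carbanion has no β-leaving group (a C5 anion would expel O1 and open the ring); the hard organolithium should then add 1,2 to the carbonyl of 4 that lies next to the alkoxy-bearing carbon, because the other carbonyl is deactivated as a vinylogous ester, and the hindered TMPH left in solution should not displace the alkoxy group of 4; the closest known reactions are the C2-lithiation of chromones with lithium amides and the addition of α-lithiated cyclic enol ethers, furans and aryllithiums to alkoxycyclobutenediones; the quaternary carbon forms as a racemate and is lost in step 9.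

Step 8
Reactants: 13 tertiary carbinol
Product: 14 (±)-4-methoxy-4-{4-oxo-2-[4-(prenyloxy)phenyl]-3-(TMSE-oxy)-4H-pyran-6-yl}-3-(TMSE-oxy)cyclobut-2-en-1-one
Conditions: MeI (10 equiv), Ag2O, 4 Å MS, MeCN, rt, dark
Reagents that add atoms: iodomethane, CI
Why: Purdie methylation (MeI/Ag2O) is the near-neutral method established for tertiary 4-hydroxycyclobutenones; it avoids both the acid that would trigger allylic transposition with loss of silylethanol and the hard methylating agents that turn 4-pyranones into 4-methoxypyrylium salts.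

Step 9
Reactants: 14 4-methoxy-4-(pyranon-6-yl)cyclobutenone
Product: 17 5-hydroxy-8-methoxy-4'-(prenyloxy)-3,7-bis(TMSE-oxy)flavone, via (Z)-vinylketene 15 (not isolated), via cyclohexadienone 16 (not isolated)
Conditions: toluene (0.01 M, degassed), 110 °C
Reagents that add atoms: none
Why: Heating cleaves the C1–C4 σ-bond of the cyclobutenone by conrotatory 4π electrocyclic opening, and the donor methoxy group turns outward (torquoselectivity), which puts the pyranone on the same side as the ketene in (Z)-vinylketene 15. Ring A then closes by thermal disrotatory 6π electrocyclisation of the dienylketene, the ketene carbon bonding to pyranone C5 (new C4a–C5 bond) to give dienone 16, whose C4a–H lies between two carbonyl groups and moves to oxygen, leaving the C5 phenol hydrogen-bonded to the C4 carbonyl. The closest known reaction type is the Moore-type thermal ring expansion of 4-alkenyl-, 4-aryl- and 4-heteroaryl-4-alkoxycyclobutenones to hydroquinone monoethers. The regiochemistry is written into the four-membered ring (C1=O becomes C5–OH, C2–H becomes C6–H, C3–OTMSE becomes C7–OTMSE, C4–OMe becomes C8–OMe), and C5 is the only carbon neighbour of pyranone C6, so there is one site of closure and no 6-methoxy isomer can form. The C5=C6 bond of the weakly aromatic pyranone behaves as an enol-ether alkene whose C5 end is nucleophilic and matches the electrophilic ketene carbon, while any (E)-ketene from inward rotation can only close back to 14. No stereocentre survives (C4 of 14 and C4a of 16 both become sp2), and 110 °C lies far below the range in which aryl prenyl ethers undergo Claisen rearrangement.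

Step 10
Reactants: 17 5-hydroxy-8-methoxy-4'-(prenyloxy)-3,7-bis(TMSE-oxy)flavone
Product: 18 3,5,7-trihydroxy-8-methoxy-4'-(prenyloxy)flavone
Conditions: TBAF (6 equiv), DMF, 60 °C, argon; AcOH quench
Reagents that add atoms: none
Why: Fluoride attacks silicon and both 2-silylethyl ethers fragment by β-elimination to ethene, Me3SiF and the phenoxide or enolate, which leaves the methyl and prenyl ethers untouched; air is excluded because flavonol anions are oxidised by oxygen.

## Compound list

1 | squaric acid (3,4-dihydroxycyclobut-3-ene-1,2-dione) | O=C1C(O)=C(O)C1=O | starting material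
2 | 3,4-bis[2-(trimethylsilyl)ethoxy]cyclobut-3-ene-1,2-dione | O=C1C(=O)C(OCC[Si](C)(C)C)=C1OCC[Si](C)(C)C | intermediate
3 | (±)-4-hydroxy-2,3-bis[2-(trimethylsilyl)ethoxy]cyclobut-2-en-1-one | O=C1C(O)C(OCC[Si](C)(C)C)=C1OCC[Si](C)(C)C | intermediate
4 | 3-[2-(trimethylsilyl)ethoxy]cyclobut-3-ene-1,2-dione | O=C1C=C(OCC[Si](C)(C)C)C1=O | intermediate
5 | 4-hydroxyphenylboronic acid pinacol ester | CC1(C)OB(c2ccc(O)cc2)OC1(C)C | starting material
6 | prenyl bromide (1-bromo-3-methylbut-2-ene) | CC(C)=CCBr | starting material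
7 | 4-(3-methylbut-2-enyloxy)phenylboronic acid pinacol ester | CC(C)=CCOc1ccc(cc1)B1OC(C)(C)C(C)(C)O1 | intermediate
8 | pyromeconic acid (3-hydroxy-4H-pyran-4-one) | O=c1ccocc1O | starting material
9 | 3-hydroxy-2-iodo-4H-pyran-4-one | O=c1ccoc(I)c1O | intermediate
10 | 2-iodo-3-[2-(trimethylsilyl)ethoxy]-4H-pyran-4-one | O=c1ccoc(I)c1OCC[Si](C)(C)C | intermediate
11 | 2-[4-(3-methylbut-2-enyloxy)phenyl]-3-[2-(trimethylsilyl)ethoxy]-4H-pyran-4-one | O=c1ccoc(-c2ccc(OCC=C(C)C)cc2)c1OCC[Si](C)(C)C | intermediate
12 | 6-lithio derivative of 11 | [Li]c1cc(=O)c(OCC[Si](C)(C)C)c(-c2ccc(OCC=C(C)C)cc2)o1 | intermediate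
13 | (±)-4-hydroxy-4-(pyranon-6-yl)-3-[2-(trimethylsilyl)ethoxy]cyclobut-2-en-1-one, pyranonyl = 4-oxo-2-[4-(prenyloxy)phenyl]-3-(TMSE-oxy)-4H-pyran-6-yl | OC1(C(=O)C=C1OCC[Si](C)(C)C)c1cc(=O)c(OCC[Si](C)(C)C)c(-c2ccc(OCC=C(C)C)cc2)o1 | intermediate
14 | (±)-4-methoxy analogue of 13 (methyl ether of the tertiary carbinol) | COC1(C(=O)C=C1OCC[Si](C)(C)C)c1cc(=O)c(OCC[Si](C)(C)C)c(-c2ccc(OCC=C(C)C)cc2)o1 | intermediate
15 | (3Z)-4-methoxy-4-(pyranon-6-yl)-3-(TMSE-oxy)buta-1,3-dien-1-one (vinylketene, pyranone cis to the ketene) | O=C=C/C(OCC[Si](C)(C)C)=C(\c1cc(=O)c(OCC[Si](C)(C)C)c(-c2ccc(OCC=C(C)C)cc2)o1)OC | intermediate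
16 | (±)-8-methoxy-2-[4-(prenyloxy)phenyl]-3,7-bis(TMSE-oxy)-4aH-chromene-4,5-dione | COC1=C2OC(-c3ccc(OCC=C(C)C)cc3)=C(OCC[Si](C)(C)C)C(=O)C2C(=O)C=C1OCC[Si](C)(C)C | intermediate
17 | 5-hydroxy-8-methoxy-4'-(prenyloxy)-3,7-bis[2-(trimethylsilyl)ethoxy]flavone | COc1c(OCC[Si](C)(C)C)cc(O)c2c(=O)c(OCC[Si](C)(C)C)c(-c3ccc(OCC=C(C)C)cc3)oc12 | intermediate
18 | 3,5,7-trihydroxy-8-methoxy-4'-(prenyloxy)flavone | COc1c(O)cc(O)c2c(=O)c(O)c(-c3ccc(OCC=C(C)C)cc3)oc12 | target

## Step count and risks

Total step count: 10. Longest linear sequence: 7 steps (8 to 18, steps 4–10).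

**1. Step 7 (bears the label "Proposed new method:").**
- What may go wrong:
  - deprotonation at C5 competing with C6, followed by expulsion of O1 and opening of the pyranone;
  - addition of the lithio species to pyranone that is not yet metalated;
  - proton transfer from the semisquarate, or conjugate addition to it, in place of 1,2-addition.
- Fallback with known reaction types, from 11 back to 13: the nucleophile is made by halogen–metal exchange instead of deprotonation with a lithium amide. Zincation of 11 with TMPZnCl·LiCl (THF, 25 °C) should give the 6-(chlorozincio)pyranone F1. This base tolerates carbonyl groups, and its site selectivity on chromones is known to be steerable between C2 and C3 by Lewis-acid additives. Iodolysis gives the 6-iodopyranone F2, on which the site of metalation can be established. Iodine–magnesium exchange with i-PrMgCl·LiCl at −78 °C gives the pyranon-6-ylmagnesium chloride F3, free of amine and less basic than 12. Its addition to 4 and an NH4Cl quench return to the route at 13.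

**2. Step 9 (key step).**
- What may go wrong: closure onto the cross-conjugated pyranone may be slower than onto a simple alkene. The reversible ring opening would then have to be driven at 140–180 °C, where the aryl prenyl ether begins to rearrange (Claisen) and the unsubstituted ketene terminus begins to oligomerise.
- Fallback, from 10 back to 17: the prenyl group is introduced after the ring expansion.
  - Suzuki–Miyaura coupling of 10 with commercial 4-(benzyloxy)phenylboronic acid pinacol ester gives the 2-[4-(benzyloxy)phenyl]pyranone F4.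
  - Metalation to the 6-lithiopyranone F5 and addition to 4 give the benzyl-series carbinol F6, and MeI/Ag2O gives the benzyl-series methyl ether F7.
  - F7 has no group that rearranges below 200 °C. It can be heated at high dilution in mesitylene or o-dichlorobenzene (165–180 °C), passing through the benzyl-series (Z)-vinylketene F8 and the benzyl-series cyclohexadienone F9 to the 4'-benzyloxyflavone F10.
  - Hydrogenolysis (H2, Pd/C, EtOAc) frees the 4'-hydroxyflavone F11.
  - Prenyl bromide 6 with K2CO3 in acetone alkylates only this phenol, because 5-OH is held in the hydrogen bond to the C4 carbonyl. This gives 17.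

**3. Step 8.**
- What may go wrong: slow etherification of the hindered tertiary alcohol, allylic transposition with loss of silylethanol on prolonged exposure to the silver salts, or methylation at the pyranone carbonyl oxygen.
- Fallback, from 13 back to 17: the methyl group is put on after ring A exists. Heating the free carbinol 13 in degassed toluene (the parent form of the same ring expansion, with hydroxyl turning outward) leads through the hydroxy-substituted (Z)-vinylketene F12 and the 8-hydroxy cyclohexadienone F13 to the 5,8-dihydroxyflavone (hydroquinone) F14, which is kept under argon. MeI (1 equiv) with K2CO3 in acetone then methylates the free 8-OH in preference to the chelated 5-OH, as is usual for 5-hydroxyflavones, and gives 17.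

## Further compounds

F1 | step 7 | 6-(chlorozincio)-2-[4-(prenyloxy)phenyl]-3-(TMSE-oxy)-4H-pyran-4-one | Cl[Zn]c1cc(=O)c(OCC[Si](C)(C)C)c(-c2ccc(OCC=C(C)C)cc2)o1
F2 | step 7 | 6-iodo-2-[4-(prenyloxy)phenyl]-3-(TMSE-oxy)-4H-pyran-4-one | Ic1cc(=O)c(OCC[Si](C)(C)C)c(-c2ccc(OCC=C(C)C)cc2)o1
F3 | step 7 | {4-oxo-2-[4-(prenyloxy)phenyl]-3-(TMSE-oxy)-4H-pyran-6-yl}magnesium chloride | Cl[Mg]c1cc(=O)c(OCC[Si](C)(C)C)c(-c2ccc(OCC=C(C)C)cc2)o1
F4 | step 9 | 2-[4-(benzyloxy)phenyl]-3-(TMSE-oxy)-4H-pyran-4-one | O=c1ccoc(-c2ccc(OCc3ccccc3)cc2)c1OCC[Si](C)(C)C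
F5 | step 9 | 6-lithio derivative of F4 | [Li]c1cc(=O)c(OCC[Si](C)(C)C)c(-c2ccc(OCc3ccccc3)cc2)o1
F6 | step 9 | (±)-4-{2-[4-(benzyloxy)phenyl]-4-oxo-3-(TMSE-oxy)-4H-pyran-6-yl}-4-hydroxy-3-(TMSE-oxy)cyclobut-2-en-1-one | OC1(C(=O)C=C1OCC[Si](C)(C)C)c1cc(=O)c(OCC[Si](C)(C)C)c(-c2ccc(OCc3ccccc3)cc2)o1
F7 | step 9 | (±)-4-{2-[4-(benzyloxy)phenyl]-4-oxo-3-(TMSE-oxy)-4H-pyran-6-yl}-4-methoxy-3-(TMSE-oxy)cyclobut-2-en-1-one | COC1(C(=O)C=C1OCC[Si](C)(C)C)c1cc(=O)c(OCC[Si](C)(C)C)c(-c2ccc(OCc3ccccc3)cc2)o1
F8 | step 9 | (3Z)-4-{2-[4-(benzyloxy)phenyl]-4-oxo-3-(TMSE-oxy)-4H-pyran-6-yl}-4-methoxy-3-(TMSE-oxy)buta-1,3-dien-1-one | O=C=C/C(OCC[Si](C)(C)C)=C(\c1cc(=O)c(OCC[Si](C)(C)C)c(-c2ccc(OCc3ccccc3)cc2)o1)OC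
F9 | step 9 | (±)-2-[4-(benzyloxy)phenyl]-8-methoxy-3,7-bis(TMSE-oxy)-4aH-chromene-4,5-dione | COC1=C2OC(-c3ccc(OCc4ccccc4)cc3)=C(OCC[Si](C)(C)C)C(=O)C2C(=O)C=C1OCC[Si](C)(C)C
F10 | step 9 | 4'-(benzyloxy)-5-hydroxy-8-methoxy-3,7-bis(TMSE-oxy)flavone | COc1c(OCC[Si](C)(C)C)cc(O)c2c(=O)c(OCC[Si](C)(C)C)c(-c3ccc(OCc4ccccc4)cc3)oc12
F11 | step 9 | 4',5-dihydroxy-8-methoxy-3,7-bis(TMSE-oxy)flavone | COc1c(OCC[Si](C)(C)C)cc(O)c2c(=O)c(OCC[Si](C)(C)C)c(-c3ccc(O)cc3)oc12
F12 | step 8 | (3Z)-4-hydroxy-4-{4-oxo-2-[4-(prenyloxy)phenyl]-3-(TMSE-oxy)-4H-pyran-6-yl}-3-(TMSE-oxy)buta-1,3-dien-1-one | O=C=C/C(OCC[Si](C)(C)C)=C(\c1cc(=O)c(OCC[Si](C)(C)C)c(-c2ccc(OCC=C(C)C)cc2)o1)O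
F13 | step 8 | (±)-8-hydroxy-2-[4-(prenyloxy)phenyl]-3,7-bis(TMSE-oxy)-4aH-chromene-4,5-dione | OC1=C2OC(-c3ccc(OCC=C(C)C)cc3)=C(OCC[Si](C)(C)C)C(=O)C2C(=O)C=C1OCC[Si](C)(C)C
F14 | step 8 | 5,8-dihydroxy-4'-(prenyloxy)-3,7-bis(TMSE-oxy)flavone | Oc1c(OCC[Si](C)(C)C)cc(O)c2c(=O)c(OCC[Si](C)(C)C)c(-c3ccc(OCC=C(C)C)cc3)oc12
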